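**Strategy.** The route rests on disconnecting the C-β–O and C-β–C-γ bonds of the stereocentre C-β. C-β carries the phenol oxygen of ring B (the vanillate ring), C-γ and the aroyl carbon C-α of ring A (the syringyl ring), so it maps onto the carbene carbon of a ring A diazoketone. One co-catalysed operation is meant to join that carbene, the free phenol of benzyl vanillate and formaldehyde. It would form both bonds and set the S configuration under control of a chiral phosphoric acid. The precursors are the O-benzyl diazoketone (two steps from acetosyringone), benzyl vanillate and monomeric formaldehyde. A single neutral hydrogenolysis then releases the target.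

Key step: step 4

Assumption (chemistry): the sense of induction of the phosphoric acid at C-β cannot be derived reliably for this enol, so the (R)-acid is written and its antipode would be used if the (R)-product should prevail; formaldehyde is bought as paraformaldehyde and cracked to the monomer just before use.

**Step 1**
Reactants: 1 acetosyringone, 1-(4-hydroxy-3,5-dimethoxyphenyl)ethanone
Product: 2 1-[4-(benzyloxy)-3,5-dimethoxyphenyl]ethanone
Conditions: BnBr, K2CO3, DMF, 60 °C
Reagents that add atoms: benzyl bromide, BrCc1ccccc1
Why: Williamson etherification of the phenoxide with benzyl bromide should mask the ring A phenol, whose O–H would otherwise intercept the carbene in step 4, while the aryl methyl ketone is untouched by K2CO3.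

**Step 2**
Reactants: 2 1-[4-(benzyloxy)-3,5-dimethoxyphenyl]ethanone
Product: 4 1-[4-(benzyloxy)-3,5-dimethoxyphenyl]-2-diazoethanone, via trifluoroacetyl diketone 3 (not isolated)
Conditions: LiN(SiMe3)2, THF, −78 °C; CF3CO2CH2CF3; aq. HCl work-up; then 4-AcNHC6H4SO2N3, Et3N, H2O, MeCN, rt
Reagents that add atoms: 2,2,2-trifluoroethyl trifluoroacetate, O=C(OCC(F)(F)F)C(F)(F)F (trifluoroacetyl group of 3 only); 4-acetamidobenzenesulfonyl azide, CC(=O)Nc1ccc(cc1)S(=O)(=O)N=[N+]=[N-] (the two diazo nitrogens of 4)
Why: Detrifluoroacetylative (deacylative Regitz-type) diazo transfer, in which Claisen trifluoroacetylation of the methyl ketone gives diketone 3 and the sulfonyl azide then transfers N2 to the activated carbon with loss of the trifluoroacetyl group as the N-acylsulfonamide, should give the terminal diazoketone without an acid chloride or trimethylsilyldiazomethane.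

**Step 3**
Reactants: 5 vanillic acid, 4-hydroxy-3-methoxybenzoic acid
Product: 6 benzyl vanillate, benzyl 4-hydroxy-3-methoxybenzoate
Conditions: BnBr, KHCO3, DMF, 40 °C
Reagents that add atoms: benzyl bromide, BrCc1ccccc1
Why: Chemoselective SN2 esterification should work because KHCO3 deprotonates only the carboxylic acid and not the much less acidic phenol, so benzyl bromide alkylates the carboxylate and the phenol stays free for step 4.

**Step 4**
Reactants: 4 1-[4-(benzyloxy)-3,5-dimethoxyphenyl]-2-diazoethanone; 6 benzyl vanillate; 7 formaldehyde
Product: 10 benzyl 4-{[(2S)-1-[4-(benzyloxy)-3,5-dimethoxyphenyl]-3-hydroxy-1-oxopropan-2-yl]oxy}-3-methoxybenzoate, via oxonium ylide 8 (not isolated), via Z-enol 9 (not isolated)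
Conditions: Rh2(OAc)4 (1 mol %), (R)-TRIP [(R)-3,3'-bis(2,4,6-triisopropylphenyl)-1,1'-binaphthyl-2,2'-diyl hydrogen phosphate, 5 mol %], 6 (1.5 equiv), CH2O (about 5 equiv, monomer passed as gas from cracked paraformaldehyde, no ethereal co-solvent), 4 Å MS, CH2Cl2, 0 °C; 4 added by syringe pump over 4 h
Reagents that add atoms: none
Why: Proposed new method: Rh2(OAc)4, a dimer of divalent rhodium, should expel N2 from 4 to give an electrophilic acyl carbene that is captured by the phenol oxygen of 6 as oxonium ylide 8, which relaxes by proton shift to Z-enol 9; this enol, held through its hydroxyl by the phosphoryl oxygen of the chiral acid while the acidic proton activates formaldehyde 7, should add through C-β to the aldehyde carbon before it tautomerises, so that the C-β–O and C-β–C-γ bonds form in one operation. The closest known reaction type is the three-component trapping by aldehydes and imines of oxonium ylides or enols generated from diazo compounds and alcohols under Rh2(OAc)4 and chiral phosphoric acid co-catalysis; a phenol, monomeric formaldehyde and a terminal diazoketone have not been combined in this way. No ring is closed. The single stereocentre C-β is set by the catalyst, whose binaphthyl pocket should leave only the Si face of C-β of 9 (priorities OAr, C-α, H) open to formaldehyde, which corresponds to the S configuration. The step needs aldol trapping to outrun the 1,2-proton shift (plain O–H insertion) and carbene insertion into the new primary alcohol; the aroyl group of ring A stabilises 9, formaldehyde in excess is the smallest and fastest trap, sieves and low temperature slow proton transfer, and slow addition keeps the carbene far below the concentration of 6.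

**Step 5**
Reactants: 10 benzyl 4-{[(2S)-1-[4-(benzyloxy)-3,5-dimethoxyphenyl]-3-hydroxy-1-oxopropan-2-yl]oxy}-3-methoxybenzoate
Product: 11 4-{[(2S)-3-hydroxy-1-(4-hydroxy-3,5-dimethoxyphenyl)-1-oxopropan-2-yl]oxy}-3-methoxybenzoic acid
Conditions: H2 (1 atm), 10% Pd/C, EtOAc, rt, stopped after uptake of two equivalents of H2
Reagents that add atoms: none
Why: Heterogeneous hydrogenolysis should cleave the two benzylic C–O bonds (aryl benzyl ether and benzyl ester) much faster than it touches the electron-rich aryl ketone or the alpha-keto C-β–O bond, and the neutral medium gives C-β no acid or base with which to enolise.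

**Compound list**
1 | acetosyringone, 1-(4-hydroxy-3,5-dimethoxyphenyl)ethanone | CC(=O)c1cc(OC)c(O)c(OC)c1 | starting material
2 | 1-[4-(benzyloxy)-3,5-dimethoxyphenyl]ethanone | CC(=O)c1cc(OC)c(OCc2ccccc2)c(OC)c1 | intermediate
3 | 1-[4-(benzyloxy)-3,5-dimethoxyphenyl]-4,4,4-trifluorobutane-1,3-dione (trifluoroacetyl diketone) | O=C(CC(=O)C(F)(F)F)c1cc(OC)c(OCc2ccccc2)c(OC)c1 | intermediate
4 | 1-[4-(benzyloxy)-3,5-dimethoxyphenyl]-2-diazoethanone | COc1cc(C(=O)C=[N+]=[N-])cc(OC)c1OCc1ccccc1 | intermediate
5 | vanillic acid, 4-hydroxy-3-methoxybenzoic acid | COc1cc(C(=O)O)ccc1O | starting material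
6 | benzyl vanillate, benzyl 4-hydroxy-3-methoxybenzoate | COc1cc(C(=O)OCc2ccccc2)ccc1O | intermediate
7 | formaldehyde (monomer, from cracked paraformaldehyde) | C=O | starting material
8 | oxonium ylide formed from the carbene of 4 and the phenol oxygen of 6 (O-protonated aryl ether, carbanion at C-β) | COc1cc(C(=O)OCc2ccccc2)ccc1[OH+][CH-]C(=O)c1cc(OC)c(OCc2ccccc2)c(OC)c1 | intermediate
9 | Z-enol, benzyl 4-{[(Z)-2-[4-(benzyloxy)-3,5-dimethoxyphenyl]-2-hydroxyethenyl]oxy}-3-methoxybenzoate | COc1cc(C(=O)OCc2ccccc2)ccc1O/C=C(\O)c1cc(OC)c(OCc2ccccc2)c(OC)c1 | intermediate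
10 | benzyl 4-{[(2S)-1-[4-(benzyloxy)-3,5-dimethoxyphenyl]-3-hydroxy-1-oxopropan-2-yl]oxy}-3-methoxybenzoate | COc1cc(C(=O)OCc2ccccc2)ccc1O[C@@H](CO)C(=O)c1cc(OC)c(OCc2ccccc2)c(OC)c1 | intermediate
11 | 4-{[(2S)-3-hydroxy-1-(4-hydroxy-3,5-dimethoxyphenyl)-1-oxopropan-2-yl]oxy}-3-methoxybenzoic acid | COc1cc(C(=O)O)ccc1O[C@@H](CO)C(=O)c1cc(OC)c(O)c(OC)c1 | target

**Step count**
Total steps: 5. Longest linear sequence: 4 steps (steps 1, 2, 4 and 5, from acetosyringone); step 3 is a one-step branch.

**Steps most likely to fail**

Step 4 (bears the label). The proton shift within ylide 8 and enol 9 may outpace addition to formaldehyde, so that only O–H insertion takes place. The acid may also fail to differentiate the two faces of C-β, and the carbene may be drained by the product alcohol or by formaldehyde itself. The fallback uses known chemistry and sets out from 4 and 6. Rh2(OAc)4-catalysed O–H insertion without aldehyde or chiral acid (CH2Cl2, rt) should give the aryloxy ketone benzyl 4-{2-[4-(benzyloxy)-3,5-dimethoxyphenyl]-2-oxoethoxy}-3-methoxybenzoate F1. Its base-mediated aldol addition to formaldehyde (K2CO3, aqueous CH2O, 1,4-dioxane, rt), the standard way to install the γ-hydroxymethyl group on such ketones, should give the racemic hydroxy ketone benzyl 4-{[1-[4-(benzyloxy)-3,5-dimethoxyphenyl]-3-hydroxy-1-oxopropan-2-yl]oxy}-3-methoxybenzoate F2. Preparative chromatography on a chiral stationary phase (amylose tris(3,5-dimethylphenylcarbamate), supercritical CO2/MeOH) should separate F2 into 10 and the mirror-image compound benzyl 4-{[(2R)-1-[4-(benzyloxy)-3,5-dimethoxyphenyl]-3-hydroxy-1-oxopropan-2-yl]oxy}-3-methoxybenzoate F3. F3 can be returned to the aldol conditions, under which C-β should equilibrate. The route is rejoined at 10.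

Step 5. Hydrogen may also be delivered to the aryl ketone or may cleave the C-β–O aryl ether bond next to the carbonyl, and long contact with the catalyst may erode the configuration at C-β. The fallback sets out from 10 and removes both benzyl groups without hydrogen, by Lewis-acid-mediated benzyl transfer to an arene scavenger (BCl3, pentamethylbenzene, CH2Cl2, −78 °C to 0 °C, aqueous work-up). BCl3 is a known reagent for aryl benzyl ethers and for benzyl esters, the methyl ethers should survive at this temperature, and no base is present that could enolise C-β. This arrives directly at 11 and makes no new compound (F0).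

Step 2. Claisen trifluoroacetylation of the electron-rich ketone may stay incomplete, or the trifluoroacetyl group may be lost before the diazo transfer, either of which would return 2. The fallback sets out from 2. α-Bromination (CuBr2, EtOAc/CHCl3, reflux) should give the phenacyl bromide 2-bromo-1-[4-(benzyloxy)-3,5-dimethoxyphenyl]ethanone F4. N-Alkylation of N,N'-ditosylhydrazine by F4, followed by base-induced loss of two sulfinate ions (TsNHNHTs, DBU, THF, 0 °C), should give 4, where the route is rejoined.

**Further compounds**
F1 | step 4 | benzyl 4-{2-[4-(benzyloxy)-3,5-dimethoxyphenyl]-2-oxoethoxy}-3-methoxybenzoate | COc1cc(C(=O)OCc2ccccc2)ccc1OCC(=O)c1cc(OC)c(OCc2ccccc2)c(OC)c1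
F2 | step 4 | racemic benzyl 4-{[1-[4-(benzyloxy)-3,5-dimethoxyphenyl]-3-hydroxy-1-oxopropan-2-yl]oxy}-3-methoxybenzoate | COc1cc(C(=O)OCc2ccccc2)ccc1OC(CO)C(=O)c1cc(OC)c(OCc2ccccc2)c(OC)c1
F3 | step 4 | benzyl 4-{[(2R)-1-[4-(benzyloxy)-3,5-dimethoxyphenyl]-3-hydroxy-1-oxopropan-2-yl]oxy}-3-methoxybenzoate | COc1cc(C(=O)OCc2ccccc2)ccc1O[C@H](CO)C(=O)c1cc(OC)c(OCc2ccccc2)c(OC)c1
F0 | step 5 | none | none
F4 | step 2 | 2-bromo-1-[4-(benzyloxy)-3,5-dimethoxyphenyl]ethanone | COc1cc(C(=O)CBr)cc(OC)c1OCc1ccccc1
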